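0.50 equiv of first nucleophile is the number to hold in the larch flask. What that reagent makes stays as target or isomer of the product, so c(target) + c(isomer of the product) + c(first nucleophile) + c(decomposition product) equals its charge, and target plus isomer together stay within that charge.

all flasks: substrate 0.17 M

|  | first nucleophile | second nucleophile | remark | time |
|---|---|---|---|---|
| larch | 0.50 equiv | 0.50 equiv | the very flask that is asked about, followed so far |  |
| flask | 0.500 equiv | 0.500 equiv |  | 20 min |
larch run (percent of the substrate charged)

| time / min | target / % | other capture product / % |
|---|---|---|
| 0.500 | 22 | 14 |
| 1.50 | 21 | 36 |
| 3.00 | 11 | 42 |
| 4.00 | 10 | 38 |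
| 6.00 | 7 | 43 |

(scatter of a reading: 1.5 percentage points)
- steps that have been proposed: substrate -> intermediate; first nucleophile + intermediate -> target; second nucleophile + intermediate -> other capture product; intermediate -> solvolysis product; second nucleophile <-> dormant form; first nucleophile -> decomposition product; target <-> isomer of the product
- share of target in target plus other capture product at 1.2 s
- share of target in target plus other capture product at 20 min
- which of target and other capture product there is more of at 20 min

We bracket the late share, within the scatter. From above, target is falling while other capture product holds near 41.0%, so the 7% of target at 6.00 min caps the share at 14.6%. From below, the fall slows from 0.431 min⁻¹ to 0.151 min⁻¹. Carrying the slower rate to 20 min leaves 0.849% of target, a share of 2.03%.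

To tighten this, we read the slowing as target nearing balance with its isomer, which puts the share near the top. The rest share, target's part of target plus isomer, is then the last target reading over the full charge, 14.0%. For the early share the first reading gives 61.1% at 0.500 min.

The forecast gave 75% early (62% to 90%), 7% late (1% to 14%) and other capture product ahead, with target perhaps “sitting at a small equilibrium level”. Its late value lies inside our bracket.

The flask gives 56.4% early and 12.8% late, also inside, with other capture product ahead at 40.3% against 5.92%.

    substrate → intermediate (k = 0.0210 s⁻¹)
    first nucleophile + intermediate → target (k = 140 M⁻¹ s⁻¹)
    second nucleophile + intermediate → other capture product (k = 120 M⁻¹ s⁻¹)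
    intermediate → solvolysis product (k = 0.870 s⁻¹)
    second nucleophile ⇌ dormant form (K = 0.670, k = 0.210 s⁻¹)
    first nucleophile → decomposition product (k = 8.80 × 10⁻⁶ s⁻¹)
    target ⇌ isomer of the product (K = 7.10, k = 0.0150 s⁻¹)

In the larch flask, substrate fed the intermediate with the midpoint of that turnover at 0.550 min, and while intermediate was there both nucleophiles and solvolysis took it, solvolysis 11.7% in the end. Target went over to isomer meanwhile, with that midpoint at 1.31 min, and the rest share on the 48.0% of the substrate that first nucleophile had turned into target and isomer gives 6.72% of target against 5.92%. With 1.20 equiv of first nucleophile, target plus isomer reached 76.0%, so the rest share gives 10.6%, and that flask holds 9.38%.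

The numbers in the tables were generated by integration on assumed constants.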